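**Impossible scaling.** Monomer in chains cannot simply follow the charge, for multiplying the west reading, taken at 0.90 M of free monomer, up to green's 3.0 M gives 169 %, more than the 100 % a charge holds.

| flask | free monomer | initiator | remark | time |
|---|---|---|---|---|
| north-east | 0.26 M | 26 mM | run made earlier |  |
| west | 0.90 M | 26 mM | run made earlier |  |
| south-west | 2.3 M | 26 mM | run made earlier |  |
| red | 1.5 M | 26 mM |  | 25 min |
| ochre | 0.25 M | 26 mM |  | 25 min |
| blue | 0.40 M | 26 mM |  | 25 min |
| amber | 0.80 M | 26 mM |  | 25 min |
| green | 3.0 M | 26 mM |  | 25 min |

| run | time / min | monomer in chains / % |
|---|---|---|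
| north-east | 2.00 | 0.6 |
| north-east | 4.00 | 1.6 |
| north-east | 8.00 | 5.0 |
| north-east | 12.0 | 8.9 |
| north-east | 25.0 | 24.5 |
| west | 5.00 | 5.5 |
| west | 10.0 | 15.3 |
| west | 15.0 | 27.7 |
| west | 20.0 | 39.8 |
| west | 25.0 | 50.6 |
| south-west | 2.00 | 2.0 |
| south-west | 6.00 | 13.9 |
| south-west | 12.0 | 34.9 |
| south-west | 20.0 | 58.4 |
| south-west | 25.0 | 69.5 |

(standard deviation of a reading: 0.3 percentage points)

- on the list of suspects stand: free monomer + initiator -> living end + monomer in chains; free monomer + living end -> monomer in chains + living end; monomer in chains -> over-reaction product; 2 initiator -> spent initiator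

- ranking by amount of monomer in chains, in percent of the free monomer charged, from high to low, at 25 min (red / ochre / blue / amber / green)
- the amount of monomer in chains, in percent of the free monomer charged of the flask you put first, at 25 min
- the amount of monomer in chains, in percent of the free monomer charged of the flask you put last, at 25 min

**Turned round.** Let X be monomer in chains as a fraction of the charge at 25 min, and Λ the natural logarithm of the charge over what remains free, which is the pseudo-first-order loss constant summed over the run. At that time Λ reads 0.281 in north-east, 0.705 in west and 1.19 in south-west. For a lighter flask to beat a heavier one, the charge exponent n, the slope of ln Λ against ln charge, would have to fall below zero. It reads 0.741 from north-east to west and 0.555 from west to south-west, the charge exponent I carry, and both stand above zero. South-west reads 19 percentage points above west, with a scatter of 0.3 points.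

**My reckoning.** I rank the flasks by charge and compute each end as a correction to its nearest run, multiplying that run's Λ by the charge ratio raised to n. Ochre, corrected from north-east with 0.741, has Λ of 0.273, so X is 23.9 %. Green, corrected from south-west with 0.555, has Λ of 1.38, so X is 74.7 %.

**The forecast.** It gives green > red > amber > blue > ochre, with 73 % first and 23.8 % last, calling green “an extrapolation, tempered by saturation”, and so it stands lower on green than my figure.

**The result.** The flasks rank green > red > amber > blue > ochre, with 72.9 % in green and 23.8 % in ochre.

    free monomer + initiator → living end + monomer in chains (k = 0.0640 M⁻¹ min⁻¹)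
    free monomer + living end → monomer in chains + living end, rate k2*[living end]*[free monomer] (k = 2.90 M⁻¹ min⁻¹)
    monomer in chains → over-reaction product (k = 3.90 × 10⁻⁵ min⁻¹)
    2 initiator → spent initiator (k = 0.860 M⁻¹ min⁻¹)

**Same reckoning.** Green's value gives Λ of 1.31, so n from south-west to green is 0.362, lower than 0.555 yet still above zero. The neighbour is ochre's recipe with 1.0 M of free monomer, which has the initiator of the west run. Corrected from west with 0.555, its Λ is 0.748, so X is 52.7 %, and that neighbour holds 52.9 % of monomer in chains.

The readings were generated by integration with made-up constants; noise was put on by code.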